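## Structural features

The target 19 is an elemane-type sesquiterpene lactone: a cyclohexane (C5–C10, elemane numbering, used throughout) in which all six ring carbons are stereogenic, cis-fused across C6–C7 to an α-methylene-γ-butyrolactone (C6–O–C12(=O)–C11(=C13H2)–C7). Going round the ring, C10 is quaternary (methyl and vinyl), C5 carries isopropenyl, C6 the lactone oxygen, C7 a tertiary hydroxyl and C11, C8 a secondary hydroxyl, and C9 the angelate ((Z)-2-methylbut-2-enoate). With β defined as the face of the C10 methyl group, the methyl, the isopropenyl group, O6, C11 and O9 are β; the vinyl group and the hydroxyls on C7 and C8 are α. In the chair that keeps isopropenyl, vinyl, C11, O8 and O9 equatorial, the C10 methyl, O6 and the C7 hydroxyl are axial, so O6/O7 are trans-diaxial, O7/O8 cis and O8/O9 trans-diequatorial, and the axial methyl screens the β face at C6, C8 and C9. Fragile are the α-methylene lactone (Michael acceptor, reduced by hydrides), the β-hydroxy lactone (dehydration, retro-aldol), the angelate (Z to E isomerisation, migration to the free O8) and the three terminal alkenes, which rule out unselective electrophilic oxidants. The real difficulty is the array C6–C7–C8–C9 of four oxygenated carbons around the ring-fusion tertiary carbinol C7, next to the quaternary C10, and the attachment of the unsaturated lactone to it. The key step exploits the trans-diaxial pair O6 (lactone)/O7 (hydroxyl) with the cis hydroxyl on C8: this is the signature of a C6–C7 epoxide formed on the face of the C8 hydroxyl and opened at C6 by the C12 carboxyl group that C7 carries through C11.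

## Logic of the disconnections

19 to 17 (through 18). The C6–O(lactone) and C7–O(hydroxyl) bonds are cut together, which removes the lactone ring and the stereocentres C6 and C7 and leaves a C6=C7 alkene that carries the acrylate on C7. The cut is made here because both oxygens are trans-diaxial and the C8 hydroxyl is cis to O7, so one oxygen atom delivered by O8 can become O7 while the C12 carboxyl supplies O6 with inversion. The forward step must pick C6=C7 among five C=C bonds and the α face; this is why O8 must be the only free hydroxyl and the step is put last.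

17 to 15 (through 16). The C11–C12 bond is cut (carbonyl carbon from CO, methoxy from methanol), and the acrylate becomes a terminal alkyne on C7; O8 is silylated. An alkyne is inert to base, hydride and the oxidants used earlier, whereas an acrylate conjugated to the ring diene is not. The forward step must add the carboxyl carbon to the internal alkyne carbon, and O8 must be blocked so that it cannot capture the acyl metal intermediate.

15 to 12 (through 14 and 13). The O9–acyl bond and the C9–H bond are cut, giving a C9 ketone. Introducing the angelate while O8 is silylated removes any need to tell O8 from O9 later. The forward reduction must deliver hydride to the α face of C9, which the axial C10 methyl should enforce.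

12 to 9 (through 11 and 10). The C8–O bond is cut and the C6=C7 alkene is moved back into conjugation, giving a cross-conjugated enynone. One enolate oxidation then installs O8 and places the alkene where the key step needs it. The forward step must oxidise the extended enolate at its α-carbon, on the α face, without touching the other alkenes.

9 to 7 (through 8). The C7–C11 bond is cut and the carbonyl is transposed from C9 to C7. This reaches a 4,4,5-trisubstituted cyclohexenone whose only stereocentres are C5 and C10. The forward sequence needs clean 1,2-addition and a [3,3] shift that ends at the neopentyl carbon C9.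

7 to 3 and 4 (through 6 and 5). The ring bonds C5–C6 and C9–C10 are cut (Diels–Alder), and the vinyl group is traced back to the formyl group of the dienophile. Both carbon-only stereocentres, including the quaternary one, then come from the geometry of one alkene and one catalyst-controlled event. The forward step must be regioselective (diene CH2 terminus to C5) and enantioselective.

3 to 1 and 2. The C=C bond between C5 and C10 of the dienophile is cut (Wittig). The forward step must give the E isomer, which translates into methyl cis to isopropenyl.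

## Other disconnections considered

Alternative 1: (the disconnection that comes to mind first) cut C7–C11, that is, add an acrylate α-carbanion equivalent to a C7 ketone, made intramolecular from O6. The forward key step would be a Nozaki–Hiyama–Kishi (CrCl2, catalytic NiCl2) or Morita–Baylis–Hillman closure of the 6-O-(2-bromoacryloyl) 7-ketone A1. The chosen plan is preferred for three reasons. A1 holds a ketone flanked by two oxygenated, epimerisable centres (C6 acyloxy, C8 silyloxy). Its O6 ester must first be placed cis to the isopropenyl group, the face that enolate oxidation would not give, so an inversion would be needed. The ester must also adopt its disfavoured conformation to close the 5-membered ring. Several more steps are expected than for the epoxide route, in which C7 is never a ketone.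

Alternative 2: cut C5–C10, the biomimetic Cope rearrangement of the (1(10)E,4E)-germacradienolide A2 through a chair transition state. The chosen plan is preferred because A2, a ten-membered diene carrying the same four oxygenated centres and the same lactone, is harder to make than 19 itself. In addition, the configuration at C5/C10 relative to C6–C9 would depend on which ring conformer rearranges, and the reaction would heat a β-hydroxy α-methylene lactone. The disconnection gives no simplification.

Alternative 3: cut C5–C6 and C9–C10 on a fully oxygenated ring. The forward key step would be a Diels–Alder reaction of the (1E,3E)-1,4-bis(silyloxy)diene A3 with the commercial dienophile A4 to give cyclohexene A5, followed by OsO4 dihydroxylation of C7=C8 anti to both allylic oxygens. Four centres would arise at once, but the trisubstituted dienophile must react with its formyl group exo and its ester endo, and A3 must be made with defined geometry at a trisubstituted enol ether. The osmylation must also precede the introduction of vinyl and isopropenyl. This forces both groups to be carried as carbonyl groups and then two olefinations, a lactone α-methylenation next to a tertiary hydroxyl and a selective acylation of O9 on a polyol. The route would be clearly longer and heavier in protecting groups.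

Key step: step 11

Assumption: the sense of induction of the chiral diol in step 2 is taken to be the one known for α-substituted acroleins; if it is the opposite, the enantiomeric diol (also commercial) is used.
Assumption: in step 11 the methyl group of the ester is taken to leave as methanol after water adds to the cyclic dioxocarbenium ion.

## Route

Step 1
Reactants: 1 2-methylprop-2-enal; 2 2-(triphenyl-λ5-phosphanylidene)propanal
Product: 3 (2E)-2,4-dimethylpenta-2,4-dienal
Conditions: toluene, 80 °C, sealed vessel
Reagents that add atoms: none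
Why: Wittig olefination of the aldehyde with a formyl-stabilised ylide; stabilised ylides give the (E)-trisubstituted alkene, which places CHO trans to the isopropenyl group as the later cis methyl/isopropenyl relationship requires.

Step 2
Reactants: 3 (2E)-2,4-dimethylpenta-2,4-dienal; 4 (1E)-3-[(tert-butyldimethylsilyl)oxy]-N,N-dimethylbuta-1,3-dien-1-amine
Product: 5 (1S,2R,6S)-4-[(tert-butyldimethylsilyl)oxy]-2-(dimethylamino)-1-methyl-6-(prop-1-en-2-yl)cyclohex-3-ene-1-carbaldehyde
Conditions: (4R,5R)-2,2-dimethyl-α,α,α′,α′-tetra(naphthalen-1-yl)-1,3-dioxolane-4,5-dimethanol (20 mol %), toluene, −78 to −40 °C; used crude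
Reagents that add atoms: none
Why: Normal-demand Diels–Alder reaction of the 1-amino-3-silyloxy diene with the enal hydrogen-bonded to the chiral diol; the nucleophilic CH2 terminus bonds to the β-carbon (C5) and the amino-bearing terminus to the α-carbon (C10). Suprafacial addition to the (E)-alkene fixes methyl cis to isopropenyl, and the diol shields one face of the enal, so C10 and C5 are set in one event (endo adduct; the amino-bearing centre is lost in step 3).

Step 3
Reactants: 5 (1S,2R,6S)-4-[(tert-butyldimethylsilyl)oxy]-2-(dimethylamino)-1-methyl-6-(prop-1-en-2-yl)cyclohex-3-ene-1-carbaldehyde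
Product: 7 (4R,5S)-4-ethenyl-4-methyl-5-(prop-1-en-2-yl)cyclohex-2-en-1-one, via vinyl silyl enol ether 6 (not isolated)
Conditions: Ph3PCH3Br, KN(SiMe3)2, THF, −78 to 0 °C; then 10% aq HF, MeCN, 0 °C to rt
Reagents that add atoms: methylenetriphenylphosphorane, C=P(c1ccccc1)(c1ccccc1)c1ccccc1
Why: Wittig methylenation of the non-enolisable aldehyde leaves the silyl enol ether and the amine untouched; aqueous HF then hydrolyses the silyl enol ether and the β-amino ketone loses dimethylamine (E1cB) to give the enone. No stereocentre is affected.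

Step 4
Reactants: 7 (4R,5S)-4-ethenyl-4-methyl-5-(prop-1-en-2-yl)cyclohex-2-en-1-one
Product: 8 (4R,5S)-4-ethenyl-4-methyl-5-(prop-1-en-2-yl)-1-[(trimethylsilyl)ethynyl]cyclohex-2-en-1-ol (both C1 epimers)
Conditions: Me3SiC≡CH, n-BuLi, THF, −78 °C; then 7, −78 to −40 °C; aq NH4Cl
Reagents that add atoms: lithium (trimethylsilyl)acetylide, [Li]C#C[Si](C)(C)C
Why: 1,2-Addition of the lithium acetylide to the enone carbonyl; the new carbinol centre is not controlled and need not be, since it is erased in step 5.

Step 5
Reactants: 8 (4R,5S)-4-ethenyl-4-methyl-5-(prop-1-en-2-yl)-1-[(trimethylsilyl)ethynyl]cyclohex-2-en-1-ol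
Product: 9 (5S,6S)-6-ethenyl-6-methyl-5-(prop-1-en-2-yl)-3-[(trimethylsilyl)ethynyl]cyclohex-2-en-1-one
Conditions: pyridinium chlorochromate (C5H5NH)[CrO3Cl], 4 Å molecular sieves, CH2Cl2, rt
Reagents that add atoms: none
Why: Babler–Dauben oxidative transposition: the tertiary allylic chromate ester (hexavalent chromium) shifts [3,3] to C9 and is oxidised there, moving the carbonyl to C9 and the alkynyl group to the β-carbon of the new enone. The ring alkene is the only useful migration terminus because the alkyne end is capped by silicon.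

Step 6
Reactants: 9 (5S,6S)-6-ethenyl-6-methyl-5-(prop-1-en-2-yl)-3-[(trimethylsilyl)ethynyl]cyclohex-2-en-1-one
Product: 12 (2R,5S,6S)-2-[(tert-butyldimethylsilyl)oxy]-6-ethenyl-6-methyl-5-(prop-1-en-2-yl)-3-[(trimethylsilyl)ethynyl]cyclohex-3-en-1-one, via potassium dienolate 10 (not isolated), via potassium alkoxide 11 (not isolated)
Conditions: KN(SiMe3)2, THF, −78 °C; 2-(phenylsulfonyl)-3-phenyloxaziridine, −78 °C; then t-BuMe2SiOSO2CF3, −78 to −20 °C
Reagents that add atoms: 2-(phenylsulfonyl)-3-phenyloxaziridine, O=S(=O)(c1ccccc1)N1OC1c1ccccc1; tert-butyldimethylsilyl trifluoromethanesulfonate, CC(C)(C)[Si](C)(C)OS(=O)(=O)C(F)(F)F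
Why: γ-Deprotonation at C6 (C10 is quaternary, so no α′-proton competes) gives the extended dienolate, which sulfonyloxaziridines hydroxylate at the α-carbon C8 with deconjugation (Davis oxidation). The pseudoaxial C10 methyl screens the β face of C8, so oxygen enters α. Silylation of the alkoxide in the same flask protects the base-sensitive β,γ-unsaturated ketol before work-up.

Step 7
Reactants: 12 (2R,5S,6S)-2-[(tert-butyldimethylsilyl)oxy]-6-ethenyl-6-methyl-5-(prop-1-en-2-yl)-3-[(trimethylsilyl)ethynyl]cyclohex-3-en-1-one
Product: 14 (1R,2R,5S,6S)-2-[(tert-butyldimethylsilyl)oxy]-6-ethenyl-3-ethynyl-6-methyl-5-(prop-1-en-2-yl)cyclohex-3-en-1-ol, via silylalkyne alcohol 13 (not isolated)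
Conditions: NaBH4, CeCl3·7H2O, MeOH, −78 to −40 °C; then K2CO3, MeOH, 0 °C to rt
Reagents that add atoms: none
Why: Luche reduction: hydride attacks the C9 carbonyl axially from the α face, away from the adjacent axial C10 methyl, giving the equatorial β-alcohol trans to O8 under non-basic conditions. Carbonate in methanol then cleaves only the C(sp)–Si bond.

Step 8
Reactants: 14 (1R,2R,5S,6S)-2-[(tert-butyldimethylsilyl)oxy]-6-ethenyl-3-ethynyl-6-methyl-5-(prop-1-en-2-yl)cyclohex-3-en-1-ol
Product: 15 (1R,2R,5S,6S)-2-[(tert-butyldimethylsilyl)oxy]-6-ethenyl-3-ethynyl-6-methyl-5-(prop-1-en-2-yl)cyclohex-3-en-1-yl (2Z)-2-methylbut-2-enoate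
Conditions: angelic acid, 2,4,6-trichlorobenzoyl chloride, Et3N, toluene, rt; then 14, 80 °C
Reagents that add atoms: angelic acid, C/C=C(/C)C(=O)O
Why: Yamaguchi esterification through the mixed anhydride without a nucleophilic amine catalyst, the usual way to acylate a hindered secondary alcohol with angelic acid without Z to E isomerisation. O9 is the only free hydroxyl, and the C9 configuration is retained.

Step 9
Reactants: 15 (1R,2R,5S,6S)-2-[(tert-butyldimethylsilyl)oxy]-6-ethenyl-3-ethynyl-6-methyl-5-(prop-1-en-2-yl)cyclohex-3-en-1-yl (2Z)-2-methylbut-2-enoate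
Product: 16 methyl 2-[(3S,4S,5R,6R)-6-[(tert-butyldimethylsilyl)oxy]-4-ethenyl-4-methyl-5-{[(2Z)-2-methylbut-2-enoyl]oxy}-3-(prop-1-en-2-yl)cyclohex-1-en-1-yl]prop-2-enoate
Conditions: Pd(OAc)2 (2 mol %), 2-(diphenylphosphino)pyridine (30 mol %), MeSO3H (20 mol %), CO (30 bar), MeOH–THF, 50 °C
Reagents that add atoms: carbon monoxide, [C-]#[O+]; methanol, CO
Why: Palladium-catalysed Markovnikov methoxycarbonylation of a terminal alkyne: the cationic palladium hydride (divalent palladium) with the P,N ligand places palladium on the internal carbon C11, and CO insertion and methanolysis give the 2-substituted acrylate. Alkenes do not react under these mild conditions, and the silyl ether on O8 prevents capture of the acyl palladium species by that oxygen.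

Step 10
Reactants: 16 methyl 2-[(3S,4S,5R,6R)-6-[(tert-butyldimethylsilyl)oxy]-4-ethenyl-4-methyl-5-{[(2Z)-2-methylbut-2-enoyl]oxy}-3-(prop-1-en-2-yl)cyclohex-1-en-1-yl]prop-2-enoate
Product: 17 methyl 2-[(3S,4S,5R,6R)-4-ethenyl-6-hydroxy-4-methyl-5-{[(2Z)-2-methylbut-2-enoyl]oxy}-3-(prop-1-en-2-yl)cyclohex-1-en-1-yl]prop-2-enoate
Conditions: HF·pyridine, pyridine, THF, 0 °C to rt
Reagents that add atoms: none
Why: Fluoride cleavage of the secondary silyl ether under buffered acidic conditions, which avoid the alkoxide that would trigger acyl migration from O9 to O8 or attack on the acrylate ester.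

Step 11
Reactants: 17 methyl 2-[(3S,4S,5R,6R)-4-ethenyl-6-hydroxy-4-methyl-5-{[(2Z)-2-methylbut-2-enoyl]oxy}-3-(prop-1-en-2-yl)cyclohex-1-en-1-yl]prop-2-enoate
Product: 19 (3aS,4S,5R,6S,7S,7aS)-6-ethenyl-3a,4-dihydroxy-6-methyl-3-methylidene-2-oxo-7-(prop-1-en-2-yl)octahydro-1-benzofuran-5-yl (2Z)-2-methylbut-2-enoate, via epoxy ester 18 (not isolated)
Conditions: VO(acac)2 (10 mol %), t-BuOOH (decane), CH2Cl2, 0 °C to rt; then camphorsulfonic acid (10 mol %), wet CH2Cl2, rt
Reagents that add atoms: tert-butyl hydroperoxide, CC(C)(C)OO; water, O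
Why: The C8 hydroxyl binds the tert-butylperoxo vanadate (pentavalent vanadium) and delivers oxygen to the neighbouring C6=C7 bond on its own α face, the known syn-selective epoxidation of cyclic allylic alcohols; the vinyl, isopropenyl, acrylate and angelate C=C bonds are not allylic to a free hydroxyl or are electron-poor and should stay intact, and the α face is also the one remote from the β isopropenyl group on C5. In 18 the ester carbonyl oxygen on C12 can reach only C6 and only from the β face, so acid-promoted opening closes the 5-membered ring with inversion at C6 (formally a 5-endo opening, the normal course of β,γ-epoxy acids and esters), and the cyclic dioxocarbenium ion loses methanol through its water adduct to give the lactone. C7 keeps the epoxide oxygen as the α tertiary hydroxyl and C6 receives the β lactone oxygen, so both centres are set as a trans pair relayed from C8 and the ring fusion is necessarily cis. The opening is trans-diaxial (Fürst–Plattner rule) in the chair that keeps isopropenyl, vinyl, C11, O8 and O9 equatorial, so reagent delivery, sterics and stereoelectronics point the same way. Attack of the carboxyl oxygen at C7 would need a β-lactone and attack of O8 an oxetane, so the regiochemistry is fixed by ring size, and transesterification of O8 onto C12 would give a trans-fused lactone across the epoxide and is not expected to compete. The step is placed last so that the α-methylene-β-hydroxy lactone never meets base, hydride or a nucleophilic catalyst.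

## Compound list

1 | 2-methylprop-2-enal (methacrolein) | CC(=C)C=O | starting material
2 | 2-(triphenyl-λ5-phosphanylidene)propanal | CC(C=O)=P(c1ccccc1)(c1ccccc1)c1ccccc1 | starting material
3 | (2E)-2,4-dimethylpenta-2,4-dienal | CC(=C)/C=C(\C)C=O | intermediate
4 | (1E)-3-[(tert-butyldimethylsilyl)oxy]-N,N-dimethylbuta-1,3-dien-1-amine | C=C(O[Si](C)(C)C(C)(C)C)/C=C/N(C)C | starting material
5 | (1S,2R,6S)-4-[(tert-butyldimethylsilyl)oxy]-2-(dimethylamino)-1-methyl-6-(prop-1-en-2-yl)cyclohex-3-ene-1-carbaldehyde | O=C[C@@]1(C)[C@H](C(=C)C)CC(O[Si](C)(C)C(C)(C)C)=C[C@H]1N(C)C | intermediate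
6 | (1R,5S,6S)-3-[(tert-butyldimethylsilyl)oxy]-6-ethenyl-N,N,6-trimethyl-5-(prop-1-en-2-yl)cyclohex-2-en-1-amine | C=C[C@@]1(C)[C@H](C(=C)C)CC(O[Si](C)(C)C(C)(C)C)=C[C@H]1N(C)C | intermediate
7 | (4R,5S)-4-ethenyl-4-methyl-5-(prop-1-en-2-yl)cyclohex-2-en-1-one | C=C[C@@]1(C)[C@H](C(=C)C)CC(=O)C=C1 | intermediate
8 | (4R,5S)-4-ethenyl-4-methyl-5-(prop-1-en-2-yl)-1-[(trimethylsilyl)ethynyl]cyclohex-2-en-1-ol (both C1 epimers) | C=C[C@@]1(C)[C@H](C(=C)C)CC(O)(C#C[Si](C)(C)C)C=C1 | intermediate
9 | (5S,6S)-6-ethenyl-6-methyl-5-(prop-1-en-2-yl)-3-[(trimethylsilyl)ethynyl]cyclohex-2-en-1-one | C=C[C@@]1(C)[C@H](C(=C)C)CC(C#C[Si](C)(C)C)=CC1=O | intermediate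
10 | potassium (5S,6S)-6-ethenyl-6-methyl-5-(prop-1-en-2-yl)-3-[(trimethylsilyl)ethynyl]cyclohexa-1,3-dien-1-olate | C=C[C@@]1(C)[C@H](C(=C)C)C=C(C#C[Si](C)(C)C)C=C1[O-].[K+] | intermediate
11 | potassium (1R,4S,5S)-5-ethenyl-5-methyl-6-oxo-4-(prop-1-en-2-yl)-2-[(trimethylsilyl)ethynyl]cyclohex-2-en-1-olate | C=C[C@@]1(C)[C@H](C(=C)C)C=C(C#C[Si](C)(C)C)[C@@H]([O-])C1=O.[K+] | intermediate
12 | (2R,5S,6S)-2-[(tert-butyldimethylsilyl)oxy]-6-ethenyl-6-methyl-5-(prop-1-en-2-yl)-3-[(trimethylsilyl)ethynyl]cyclohex-3-en-1-one | C=C[C@@]1(C)[C@H](C(=C)C)C=C(C#C[Si](C)(C)C)[C@@H](O[Si](C)(C)C(C)(C)C)C1=O | intermediate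
13 | (1R,2R,5S,6S)-2-[(tert-butyldimethylsilyl)oxy]-6-ethenyl-6-methyl-5-(prop-1-en-2-yl)-3-[(trimethylsilyl)ethynyl]cyclohex-3-en-1-ol | C=C[C@@]1(C)[C@H](C(=C)C)C=C(C#C[Si](C)(C)C)[C@@H](O[Si](C)(C)C(C)(C)C)[C@@H]1O | intermediate
14 | (1R,2R,5S,6S)-2-[(tert-butyldimethylsilyl)oxy]-6-ethenyl-3-ethynyl-6-methyl-5-(prop-1-en-2-yl)cyclohex-3-en-1-ol | C=C[C@@]1(C)[C@H](C(=C)C)C=C(C#C)[C@@H](O[Si](C)(C)C(C)(C)C)[C@@H]1O | intermediate
15 | (1R,2R,5S,6S)-2-[(tert-butyldimethylsilyl)oxy]-6-ethenyl-3-ethynyl-6-methyl-5-(prop-1-en-2-yl)cyclohex-3-en-1-yl (2Z)-2-methylbut-2-enoate | C=C[C@@]1(C)[C@H](C(=C)C)C=C(C#C)[C@@H](O[Si](C)(C)C(C)(C)C)[C@@H]1OC(=O)/C(C)=C\C | intermediate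
16 | methyl 2-[(3S,4S,5R,6R)-6-[(tert-butyldimethylsilyl)oxy]-4-ethenyl-4-methyl-5-{[(2Z)-2-methylbut-2-enoyl]oxy}-3-(prop-1-en-2-yl)cyclohex-1-en-1-yl]prop-2-enoate | C=C[C@@]1(C)[C@H](C(=C)C)C=C(C(=C)C(=O)OC)[C@@H](O[Si](C)(C)C(C)(C)C)[C@@H]1OC(=O)/C(C)=C\C | intermediate
17 | methyl 2-[(3S,4S,5R,6R)-4-ethenyl-6-hydroxy-4-methyl-5-{[(2Z)-2-methylbut-2-enoyl]oxy}-3-(prop-1-en-2-yl)cyclohex-1-en-1-yl]prop-2-enoate | C=C[C@@]1(C)[C@H](C(=C)C)C=C(C(=C)C(=O)OC)[C@@H](O)[C@@H]1OC(=O)/C(C)=C\C | intermediate
18 | methyl 2-[(1S,2S,3R,4S,5S,6R)-4-ethenyl-2-hydroxy-4-methyl-3-{[(2Z)-2-methylbut-2-enoyl]oxy}-5-(prop-1-en-2-yl)-7-oxabicyclo[4.1.0]heptan-1-yl]prop-2-enoate | C=C[C@@]1(C)[C@H](C(=C)C)[C@H]2O[C@@]2(C(=C)C(=O)OC)[C@@H](O)[C@@H]1OC(=O)/C(C)=C\C | intermediate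
19 | (3aS,4S,5R,6S,7S,7aS)-6-ethenyl-3a,4-dihydroxy-6-methyl-3-methylidene-2-oxo-7-(prop-1-en-2-yl)octahydro-1-benzofuran-5-yl (2Z)-2-methylbut-2-enoate | C=C[C@@]1(C)[C@H](C(=C)C)[C@@H]2OC(=O)C(=C)[C@]2(O)[C@@H](O)[C@@H]1OC(=O)/C(C)=C\C | target

## Step count and least certain steps

Total step count: 11. Longest linear sequence: 11 steps (1 and 2 to 19; 4 is purchased).

Step 11 (key step). The most likely failure is oxidation of the allylic alcohol to the enone instead of oxygen transfer to the alkene. The reactive geometry needs a pseudoaxial C8 hydroxyl, which costs several axial substituents, and the C6=C7 bond is conjugated to the acrylate; loss of facial control would follow from the same cause.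

Step 2. The β-substituted, conjugated dienal may be activated too weakly by hydrogen bonding at low temperature, so that an uncatalysed background reaction erodes the enantioselectivity. The fallback moves the chirality into the diene and sets out from 3. 4-Methoxybut-3-en-2-one and (2R,5R)-2,5-diphenylpyrrolidine give the vinylogous amide F1 by amine exchange, and KN(SiMe3)2/t-BuMe2SiCl converts it to the C2-symmetric amino silyloxy diene F2. Thermal Diels–Alder reaction of F2 with 3 (toluene, rt) gives the auxiliary-bearing cycloadduct F3. Methylenation to the vinyl compound F4 and aqueous HF in the same flask, as in step 3, release the auxiliary and return to the route at 7.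

Step 6. Attack of the oxidant at the γ-carbon C6, or base-induced conjugation of the β,γ-unsaturated ketol to a diosphenol before it is silylated, would lose the C8 centre. The fallback avoids the enolate and sets out from 9. t-BuOOH/DBU epoxidises the enone C7=C8 bond on the α face (trans to the C5 isopropenyl group) to give the epoxy ketone F5. t-BuMe2SiOSO2CF3/DBU then isomerises the epoxide to the allylic silyl ether by removal of a C6 proton, which returns to the route at 12.

Step 8. Acylation of the C9 hydroxyl, flanked by the quaternary C10 and the silylated O8, may stall, and forcing conditions invite Z to E isomerisation to the tiglate. The fallback builds the Z-alkene in place and sets out from 14. DCC/DMAP esterification with 2-[bis(2,2,2-trifluoroethoxy)phosphoryl]propanoic acid gives the phosphonate ester F6. Still–Gennari olefination with acetaldehyde (KN(SiMe3)2, 18-crown-6, THF, −78 °C) then returns to the route at 15.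

Step 9. Hydropalladation of the conjugated enyne may lose regiocontrol (linear ester, or addition across the diene system), and the palladium hydride may isomerise the angelate. The fallback fixes the regiochemistry in a separate hydrometalation and sets out from 15. [Cp*Ru(MeCN)3]PF6-catalysed Markovnikov hydrostannation with Bu3SnH gives the 1-stannylvinyl compound F7. PdCl2(PPh3)2-catalysed coupling of F7 with methyl chloroformate (toluene, 80 °C) returns to the route at 16.

## Further compounds

F1 | step 2 | (3E)-4-[(2R,5R)-2,5-diphenylpyrrolidin-1-yl]but-3-en-2-one | CC(=O)/C=C/N1[C@@H](c2ccccc2)CC[C@@H]1c1ccccc1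
F2 | step 2 | (2R,5R)-1-{(1E)-3-[(tert-butyldimethylsilyl)oxy]buta-1,3-dien-1-yl}-2,5-diphenylpyrrolidine | C=C(O[Si](C)(C)C(C)(C)C)/C=C/N1[C@@H](c2ccccc2)CC[C@@H]1c1ccccc1
F3 | step 2 | (1S,2R,6S)-4-[(tert-butyldimethylsilyl)oxy]-2-[(2R,5R)-2,5-diphenylpyrrolidin-1-yl]-1-methyl-6-(prop-1-en-2-yl)cyclohex-3-ene-1-carbaldehyde | O=C[C@@]1(C)[C@H](C(=C)C)CC(O[Si](C)(C)C(C)(C)C)=C[C@H]1N3[C@@H](c4ccccc4)CC[C@@H]3c5ccccc5
F4 | step 2 | (2R,5R)-1-[(1R,5S,6S)-3-[(tert-butyldimethylsilyl)oxy]-6-ethenyl-6-methyl-5-(prop-1-en-2-yl)cyclohex-2-en-1-yl]-2,5-diphenylpyrrolidine | C=C[C@@]1(C)[C@H](C(=C)C)CC(O[Si](C)(C)C(C)(C)C)=C[C@H]1N3[C@@H](c4ccccc4)CC[C@@H]3c5ccccc5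
F5 | step 6 | (1R,3S,4S,6S)-3-ethenyl-3-methyl-4-(prop-1-en-2-yl)-6-[(trimethylsilyl)ethynyl]-7-oxabicyclo[4.1.0]heptan-2-one | C=C[C@@]1(C)[C@H](C(=C)C)C[C@@]2(C#C[Si](C)(C)C)O[C@H]2C1=O
F6 | step 8 | (1R,2R,5S,6S)-2-[(tert-butyldimethylsilyl)oxy]-6-ethenyl-3-ethynyl-6-methyl-5-(prop-1-en-2-yl)cyclohex-3-en-1-yl 2-[bis(2,2,2-trifluoroethoxy)phosphoryl]propanoate (both epimers at the propanoate carbon) | C=C[C@@]1(C)[C@H](C(=C)C)C=C(C#C)[C@@H](O[Si](C)(C)C(C)(C)C)[C@@H]1OC(=O)C(C)P(=O)(OCC(F)(F)F)OCC(F)(F)F
F7 | step 9 | (1R,2R,5S,6S)-2-[(tert-butyldimethylsilyl)oxy]-6-ethenyl-6-methyl-5-(prop-1-en-2-yl)-3-[1-(tributylstannyl)ethenyl]cyclohex-3-en-1-yl (2Z)-2-methylbut-2-enoate | C=C[C@@]1(C)[C@H](C(=C)C)C=C(C(=C)[Sn](CCCC)(CCCC)CCCC)[C@@H](O[Si](C)(C)C(C)(C)C)[C@@H]1OC(=O)/C(C)=C\C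
A1 | alternative 1 | cyclohexanone with 5β-isopropenyl, 6β-(2-bromoprop-2-enoyl)oxy, 7-oxo, 8α-(tert-butyldimethylsilyl)oxy, 9β-angeloyloxy, 10β-methyl and 10α-vinyl groups | C=C[C@@]1(C)[C@H](C(=C)C)[C@H](OC(=O)C(Br)=C)C(=O)[C@@H](O[Si](C)(C)C(C)(C)C)[C@@H]1OC(=O)/C(C)=C\C
A2 | alternative 2 | (1(10)E,4E)-germacra-1(10),4,11(13)-trien-6,12-olide with the 7-hydroxy, 8-hydroxy and 9-angeloyloxy groups configured as in 19 | C/C1=C\CC/C(C)=C/[C@@H]2OC(=O)C(=C)[C@]2(O)[C@@H](O)[C@@H]1OC(=O)/C(C)=C\C
A3 | alternative 3 | methyl (3E,4E)-5-[(tert-butyldimethylsilyl)oxy]-3-{[(tert-butyldimethylsilyl)oxy]methylidene}pent-4-enoate | COC(=O)C/C(=C\O[Si](C)(C)C(C)(C)C)/C=C/O[Si](C)(C)C(C)(C)C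
A4 | alternative 3 | ethyl (2E)-3-methyl-4-oxobut-2-enoate | CCOC(=O)/C=C(\C)C=O
A5 | alternative 3 | ethyl cyclohex-3-ene-1-carboxylate with 2β,5β-bis[(tert-butyldimethylsilyl)oxy], 3-(2-methoxy-2-oxoethyl), 6α-formyl, 6β-methyl and 1β-ethoxycarbonyl groups | O=C[C@@]1(C)[C@H](C(=O)OCC)[C@H](O[Si](C)(C)C(C)(C)C)C(CC(=O)OC)=C[C@@H]1O[Si](C)(C)C(C)(C)C
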